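The 17-membered ring is opened at the ethylene bridge between ring A (the 5-substituted 3-aryloxycatechol) and ring D (the ortho-phenylene). Both bridge carbons are benzylic, so each is carried as an aryl aldehyde. An intramolecular McMurry coupling of the open-chain dialdehyde 8 forms the bridge C–C bond and closes the macrocycle in one operation, at the stilbene level; hydrogenation and demethylation finish. The feature exploited is the ortho relation on ring D between the ether oxygen and the bridge carbon: the formyl group first activates 2-fluorobenzaldehyde for the SNAr that builds the C–O–D ether, then becomes the coupling terminus. Ring A arrives as a formyl phenol by Ullmann coupling.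

Key step: step 5

Remark on the chemistry: ring A is the catechol ring bearing the aryloxy group, ring B the para-phenylene, ring C the catechol ring bearing the ortho aryloxy group, ring D the ortho-phenylene. The target has no stereocentre. The alkene geometries of 3 and 10 are not controlled (drawn E and Z respectively) and are erased by the reductions in steps 2 and 6.

Step 1
Reactants: 1 2-hydroxy-3,4-dimethoxybenzaldehyde; 2 (4-bromobenzyl)triphenylphosphonium bromide
Product: 3 6-[2-(4-bromophenyl)ethenyl]-2,3-dimethoxyphenol (E/Z mixture expected)
Conditions: KOtBu (2.2 equiv), THF, 0 °C to rt; aq. NH4Cl work-up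
Reagents that add atoms: none
Why: Wittig olefination, in which the semi-stabilised benzylic ylide made from 2 should add to the formyl group of 1 (held as its potassium phenoxide by the second equivalent of base) to give the stilbene, whose E/Z ratio is irrelevant because step 2 saturates the double bond.

Step 2
Reactants: 3 6-[2-(4-bromophenyl)ethenyl]-2,3-dimethoxyphenol
Product: 4 6-[2-(4-bromophenyl)ethyl]-2,3-dimethoxyphenol
Conditions: p-toluenesulfonyl hydrazide (excess, in portions), NaOAc, DME/H2O, reflux
Reagents that add atoms: none
Why: Diimide reduction, in which diimide released from the sulfonyl hydrazide should deliver two hydrogens to the stilbene C=C in a concerted syn transfer and leave untouched the aryl bromide that hydrogenation over palladium would endanger.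

Step 3
Reactants: 4 6-[2-(4-bromophenyl)ethyl]-2,3-dimethoxyphenol; 5 2-fluorobenzaldehyde
Product: 6 2-{6-[2-(4-bromophenyl)ethyl]-2,3-dimethoxyphenoxy}benzaldehyde
Conditions: K2CO3, DMF, 130 °C
Reagents that add atoms: none
Why: Nucleophilic aromatic substitution (addition–elimination), in which the ortho formyl group stabilises the negative charge built up on attack of the phenoxide and fluoride leaves, while the unactivated aryl bromide of 4 should not react.

Step 4
Reactants: 6 2-{6-[2-(4-bromophenyl)ethyl]-2,3-dimethoxyphenoxy}benzaldehyde; 7 3-hydroxy-4,5-dimethoxybenzaldehyde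
Product: 8 3-(4-{2-[2-(2-formylphenoxy)-3,4-dimethoxyphenyl]ethyl}phenoxy)-4,5-dimethoxybenzaldehyde
Conditions: CuI (10 mol%), N,N-dimethylglycine hydrochloride (30 mol%), Cs2CO3, 1,4-dioxane, 100 °C
Reagents that add atoms: none
Why: Ullmann-type diaryl ether synthesis, in which ligated monovalent copper should couple the aryl bromide of ring B to the caesium phenoxide of 7, and both formyl groups, lacking α-hydrogens, should tolerate the carbonate base.

Step 5
Reactants: 8 3-(4-{2-[2-(2-formylphenoxy)-3,4-dimethoxyphenyl]ethyl}phenoxy)-4,5-dimethoxybenzaldehyde
Product: 10 macrocyclic stilbene tetramethyl ether (CH=CH bridge between rings A and D; Z expected), via titanium pinacolate 9 (not isolated)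
Conditions: TiCl4, Zn dust, pyridine, THF, reflux; slow syringe-pump addition of 8 (final concentration about 1 mM); aq. K2CO3 work-up
Reagents that add atoms: none
Why: Intramolecular McMurry coupling, in which low-valent titanium made from TiCl4 and Zn transfers one electron to each formyl group, the two titanium-bound ketyl radicals combine to form the new C–C bond as titanium pinacolate 9, and deoxygenation on titanium then gives the CH=CH bridge. The closest known reaction type is the McMurry macrocyclisation of aryl dialdehydes to cyclophane stilbenes. The 17-membered ring is closed end to end by this radical–radical combination of the two chain termini, which are the same functional group, so no cross-selectivity between unlike partners is required. No stereocentre remains in 10: both diastereomeric pinacolates should deoxygenate, and the alkene geometry (Z expected as the less strained isomer) is erased in step 6. The selectivity needed is intra- over intermolecular coupling, which slow addition into a dilute slurry should secure, helped by the flexible saturated B–C bridge and the two ortho-linked rings C and D, which fold the chain and bring the formyl groups of rings A and D together. Aryl methyl ethers and diaryl ethers are inert to the reagent, and pyridine tempers its Lewis acidity.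

Step 6
Reactants: 10 macrocyclic stilbene tetramethyl ether
Product: 11 tetra-O-methyl ether of the target (saturated macrocycle)
Conditions: H2 (1 atm), 10% Pd/C, EtOAc, rt
Reagents that add atoms: none
Why: Heterogeneous catalytic hydrogenation, which should reduce the disubstituted stilbene C=C of either geometry to the same bibenzyl bridge without hydrogenolysis of the aryl methyl ethers or diaryl ethers.

Step 7
Reactants: 11 tetra-O-methyl ether of the target
Product: 12 CNP0114693.0 (target tetraphenol)
Conditions: BBr3 (8 equiv), CH2Cl2, −78 °C to rt; then ice-water, work-up under argon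
Reagents that add atoms: none
Why: Lewis acid cleavage of aryl methyl ethers, in which BBr3 coordinates each methoxy oxygen and bromide removes the methyl group by SN2, whereas the two diaryl ether bonds offer no sp3 carbon for attack and should survive.

Compound list
1 | 2-hydroxy-3,4-dimethoxybenzaldehyde | O=Cc1ccc(OC)c(OC)c1O | starting material
2 | (4-bromobenzyl)triphenylphosphonium bromide | [Br-].Brc1ccc(C[P+](c2ccccc2)(c2ccccc2)c2ccccc2)cc1 | starting material
3 | 6-[2-(4-bromophenyl)ethenyl]-2,3-dimethoxyphenol (E/Z mixture expected, drawn E) | Oc1c(/C=C/c2ccc(Br)cc2)ccc(OC)c1OC | intermediate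
4 | 6-[2-(4-bromophenyl)ethyl]-2,3-dimethoxyphenol | Oc1c(CCc2ccc(Br)cc2)ccc(OC)c1OC | intermediate
5 | 2-fluorobenzaldehyde | O=Cc1ccccc1F | starting material
6 | 2-{6-[2-(4-bromophenyl)ethyl]-2,3-dimethoxyphenoxy}benzaldehyde | O=Cc1ccccc1Oc1c(CCc2ccc(Br)cc2)ccc(OC)c1OC | intermediate
7 | 3-hydroxy-4,5-dimethoxybenzaldehyde | O=Cc1cc(O)c(OC)c(OC)c1 | starting material
8 | 3-(4-{2-[2-(2-formylphenoxy)-3,4-dimethoxyphenyl]ethyl}phenoxy)-4,5-dimethoxybenzaldehyde | O=Cc1ccccc1Oc1c(CCc2ccc(Oc3cc(C=O)cc(OC)c3OC)cc2)ccc(OC)c1OC | intermediate
9 | titanium pinacolate (formal divalent titanium diolate of the macrocyclic 1,2-diol tetramethyl ether; diastereomer mixture, stereocentres not controlled; not isolated) | COc1cc2cc(c1OC)Oc1ccc(cc1)CCc1ccc(OC)c(OC)c1Oc1ccccc1C1O[Ti]OC12 | intermediate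
10 | macrocyclic stilbene tetramethyl ether (target skeleton with four OMe in place of OH and CH=CH in place of the A–D CH2CH2; drawn Z) | COc1cc2cc(c1OC)Oc1ccc(cc1)CCc1ccc(OC)c(OC)c1Oc1ccccc1/C=C\2 | intermediate
11 | tetra-O-methyl ether of the target (saturated macrocycle) | COc1cc2cc(c1OC)Oc1ccc(cc1)CCc1ccc(OC)c(OC)c1Oc1ccccc1CC2 | intermediate
12 | CNP0114693.0 (macrocyclic bis(bibenzyl) tetraphenol) | Oc1cc2cc(c1O)Oc1ccc(cc1)CCc1ccc(O)c(O)c1Oc1ccccc1CC2 | target

Total step count: 7. Longest linear sequence: 7 steps (from 1 to 12).

Steps most likely to fail

Step 5 (macrocyclisation). If closure to the cyclic stilbene is slow, intermolecular coupling to dimers and oligomers, or arrest at the pinacol stage, may take over. The fallback sets out from 8 and comes back to the route at 11, bypassing 9, 10 and step 6. NaBH4 in MeOH/THF should reduce both formyl groups to the bis(hydroxymethyl) compound F1. PBr3 in CH2Cl2 at 0 °C should convert it into the bis(bromomethyl) compound F2. An intramolecular Wurtz coupling (Na, catalytic tetraphenylethylene, THF, high dilution) should then join the two benzylic carbons directly at the saturated level, avoiding any strain of a cyclic stilbene, and give 11.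

Step 4 (Ullmann coupling). Oxidative addition to the electron-neutral aryl bromide may be slow, and prolonged heating with carbonate may degrade the two formyl groups, leaving conversion low. The fallback sets out from 6 and comes back at 8. Miyaura borylation of 6 (bis(pinacolato)diboron, PdCl2(dppf) where dppf is 1,1'-bis(diphenylphosphino)ferrocene, KOAc, dioxane, 80 °C) should give the aryl pinacol boronate F3. NaIO4 and NH4OAc in acetone/water should free the arylboronic acid F4. A Chan–Lam coupling of F4 with phenol 7 (Cu(OAc)2, pyridine, 4 Å molecular sieves, CH2Cl2, air, rt) should form the same diaryl ether 8 at room temperature by an oxidative copper cycle that needs no aryl halide.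

Step 3 (SNAr). Attack of the hindered 2,6-disubstituted phenoxide may be sluggish, so base-induced disproportionation and decomposition of 2-fluorobenzaldehyde at 130 °C may outpace ether formation. The fallback sets out from 4 and comes back at 6. SNAr with 2-fluorobenzonitrile (K2CO3, DMF, 100 °C), a stronger and base-stable activating group, should give 2-{6-[2-(4-bromophenyl)ethyl]-2,3-dimethoxyphenoxy}benzonitrile F5. Partial reduction with i-Bu2AlH (toluene, −78 °C) and acidic work-up should then deliver aldehyde 6 with the aryl bromide intact.

Further compounds
F1 | step 5 | [3-(4-{2-[2-(2-(hydroxymethyl)phenoxy)-3,4-dimethoxyphenyl]ethyl}phenoxy)-4,5-dimethoxyphenyl]methanol (bis(hydroxymethyl) compound) | OCc1ccccc1Oc1c(CCc2ccc(Oc3cc(CO)cc(OC)c3OC)cc2)ccc(OC)c1OC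
F2 | step 5 | bis(bromomethyl) compound corresponding to F1 | BrCc1ccccc1Oc1c(CCc2ccc(Oc3cc(CBr)cc(OC)c3OC)cc2)ccc(OC)c1OC
F3 | step 4 | 2-{2,3-dimethoxy-6-[2-(4-(4,4,5,5-tetramethyl-1,3,2-dioxaborolan-2-yl)phenyl)ethyl]phenoxy}benzaldehyde | O=Cc1ccccc1Oc1c(CCc2ccc(B3OC(C)(C)C(C)(C)O3)cc2)ccc(OC)c1OC
F4 | step 4 | (4-{2-[2-(2-formylphenoxy)-3,4-dimethoxyphenyl]ethyl}phenyl)boronic acid | O=Cc1ccccc1Oc1c(CCc2ccc(B(O)O)cc2)ccc(OC)c1OC
F5 | step 3 | 2-{6-[2-(4-bromophenyl)ethyl]-2,3-dimethoxyphenoxy}benzonitrile | N#Cc1ccccc1Oc1c(CCc2ccc(Br)cc2)ccc(OC)c1OC
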